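All runs come from a simulation for substances that don't exist, noise included.

As the chemist who has to call this flask, I start from the runs made so far.

| flask | substrate | coupling partner | free catalyst | remark | time |
|---|---|---|---|---|---|
| north-west | 0.56 M | 0.40 M | 80 mM | run made earlier |  |
| north-east | 0.88 M | 0.40 M | 80 mM | run made earlier |  |
| west | 0.40 M | 0.20 M | 80 mM | run made earlier |  |
| flask | 0.40 M | 0.400 M | 80 mM |  | 3.0 min |

| run | time / s | target / % |
|---|---|---|
| north-west | 12.0 | 9 |
| north-west | 20.0 | 13 |
| north-west | 25.0 | 13 |
| north-west | 40.0 | 21 |
| north-west | 50.0 | 21 |
| north-west | 80.0 | 19 |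
| north-west | 120 | 15 |
| north-east | 12.0 | 7 |
| north-east | 20.0 | 9 |
| north-east | 25.0 | 14 |
| north-east | 40.0 | 13 |
| north-east | 50.0 | 16 |
| north-east | 80.0 | 12 |
| north-east | 120 | 10 |
| west | 12.0 | 4 |
| west | 20.0 | 11 |
| west | 40.0 | 18 |
| west | 60.0 | 17 |
| west | 120 | 11 |

(each reading ± 1.5 percentage points)

* when, up to 3.0 min, the flask holds most target
* the amount of target, in percent of the substrate charged, at that time

The zero of my scale is the flask with equal charges: with one coupling partner per substrate, a peak counted on the substrate is the same number as that peak counted on the partner. So I turn each run into its partner share, the highest target reading counted on the charge of coupling partner, which is the limiting reagent by charge in the north-west run.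

The first way uses the west run, which has the flask's substrate charge. Its reading of 18% gives a share of 36.0%. The second way uses the north-west and north-east runs, which have the flask's partner charge. They give shares of 29.4% and 35.2%, a rise of 0.181 L mol⁻¹, my substrate slope. Walking back to 0.40 M gives 26.5%.

The two ways part by 9.5 percentage points, and a single west reading carries 3 points. I judge that the west way cheats: it carries a share from 0.20 M of partner to 0.400 M as if that change moved nothing, and I have no run at the flask's substrate charge that tests this, while the line keeps the partner at the flask's charge and changes the substrate, though it rests on two readings. So I commit to the line.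

The forecast gives 26% at 0.75 min, on its ground that “Peak yield tracks the partner/substrate ratio”. Its amount stands close to mine, and I take its time, for which I have no reckoning of my own.

The flask holds 27.2% at 0.860 min, and 12.9% at 3.00 min, so left to the end it keeps half of its peak target.

    substrate + free catalyst ⇌ catalyst intermediate A (K = 4.10 L mol⁻¹, k = 23.0 L mol⁻¹ s⁻¹)
    coupling partner + catalyst intermediate A → catalyst intermediate B (k = 1.00 L mol⁻¹ s⁻¹)
    catalyst intermediate B ⇌ by-product + catalyst intermediate C (K = 37.0 M, k = 0.200 s⁻¹)
    catalyst intermediate C → catalyst intermediate D (k = 0.360 s⁻¹)
    catalyst intermediate D → free catalyst + target (k = 28.0 s⁻¹)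
    target ⇌ isomer of the product (K = 4.40, k = 0.0140 s⁻¹)
    2 coupling partner → self-condensation product (k = 0.0870 L mol⁻¹ s⁻¹)

On equal charges, the flask's peak is a partner share of 27.2%, against 26.5% from my slope. For the neighbour flask with 0.68 M of substrate, whose charge lies between those of the north-west and north-east runs, the slope gives 18.6% of its substrate; the computed peak is 18.0%.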